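Take the target reading at 6.00 min as the measure of the south-east run and divide it by the catalyst charged and by that time, which gives the turnover frequency, target made per catalyst charged per unit time, here a reading averaged over that interval, 8.33 min⁻¹.

- south-east: starting material 0.49 M; free catalyst 1.1 mol%; the very flask that is asked about, followed so far
- flask: starting material 0.49 M; free catalyst 1.1 mol%

south-east run (percent of the starting material charged)

| time / min | target / % | starting material / % |
|---|---|---|
| 6.00 | 55 | 42 |
| 12.0 | 100 | 3 |
| 30.0 | 100 | 0 |
| 80.0 | 101 | 0 |

(standard deviation of a reading: 1.5 percentage points)

- what was read earlier has a scatter of 1.5 percentage points, one standard deviation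
- no earlier run changes the charge of free catalyst; that part of a forecast is a guess

- apparent order in free catalyst when 20% of the starting material are converted (percent change of the rate of making target for one percent more free catalyst charged)

Does that pace hold while starting material is used up? Try first order on the south-east run: the 42% left at 6.00 min ought to become 17.6% at 12.0 min, yet the reading there is 3%, which is less, so drop first order. Then put the pace back in: at 8.33 min⁻¹ the whole charge turns over in 10.9 min, earlier than 12.0 min, where target reads 100%, so the pace survives the test, and 20% conversion falls at 2.18 min, inside the first interval. Take the rate there, then, as turnover frequency times the [free catalyst] charged, which is my reckoning of an order of 1, a guess as long as no run changes the charge. The forecast says 0.9, a little lower than my figure, and it starts from a saturated catalyst, where “rate scales with total catalyst”.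

The flask gives 1.0, so the forecast holds within its margin, and the rate of 2.53 M h⁻¹ at 2.26 min comes to 7.82 min⁻¹ per catalyst charged, the same measure taken at one moment, where the south-east reading gave 8.33 min⁻¹ as an average up to 6.00 min.

    starting material + free catalyst → catalyst intermediate (k = 15.0 L mol⁻¹ s⁻¹)
    catalyst intermediate → free catalyst + target (k = 0.290 s⁻¹)
    starting material + catalyst intermediate ⇌ idle complex, settled at all times (K = 3.00 L mol⁻¹)

While starting material lasted in this flask, free catalyst took it up and catalyst intermediate gave target, with a half-life by that step of 0.040 min at 0.0913 h, and the rate of making target rose to 1.4 times its value at 20% conversion by 0.120 h and to 1.5 times by 0.140 h. By 0.600 h the first step had 100% of its turnover up to the marked time behind it, with starting material at 0% and free catalyst back at 100% of the catalyst charged.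

The data were computed with constants of no real substance; noise was put on by code.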